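## Retrosynthetic overview
1. The target is a chain of six rings, F–E–D–C–B–A, joined only by aryl ether oxygens. It comes from its pentadecamethyl ether by one global O-demethylation.
2. Rings A, B and C are removed one at a time at the hindered C–O bond (phenol + aryl halide, Ullmann). Rings C and B each come from 4-bromo-3,5-dimethoxybenzaldehyde, and Baeyer–Villiger oxidation of its CHO gives the next phenol. Ring A is 2-iodo-1,3,5-trimethoxybenzene.
3. Ring D, the only pentaoxygenated ring, is built de novo. Bond D4–D5 joins two carbonyl-level carbons: 1-methoxyvinyllithium (an acetyl anion equivalent) attacks one C=O of an aryl methyl squarate. Bond D1–D6 then forms by 4π opening and 6π closure of the cyclobutenone.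
4. The aryl methyl squarate comes from squaric acid dichloride, MeOH and the E–F phenol. The E–F phenol comes from 3,4,5-trimethoxyphenol and 4-bromo-3,5-dimethoxybenzaldehyde.
5. Ring order: F and E (bought arenes) are joined first, D is the only ring formed (step 4), then C, B and A (bought arenes) are added outward.

Assumption: the SMILES contains no stereocentre, stereogenic double bond or configurationally stable axis, so the target is achiral and nothing needs to be controlled or resolved.

Lettering: A is the terminal 2,4,6-trihydroxyphenyl ring and F is the terminal 3,4,5-trihydroxyphenyl ring. In ring D, D1 carries O–ring C, D2 carries O–ring E, D3 to D5 carry OH, and D6 carries H.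

## Route

Step 1
Reactants: 1 3,4,5-trimethoxyphenol; 2 4-bromo-3,5-dimethoxybenzaldehyde
Product: 3 3,5-dimethoxy-4-(3,4,5-trimethoxyphenoxy)benzaldehyde (rings F-E aldehyde)
Conditions: CuI (10 mol %), picolinic acid (20 mol %), K3PO4 (2 equiv), DMSO, 90 °C, Ar
Reagents that add atoms: none
Why: Ullmann-type diaryl ether coupling with monovalent copper works here because the bromide of 2 is activated by its para formyl group, the picolinic acid ligand suits di-ortho-substituted halides, and phenol 1 has both ortho positions free; no stereocentre is formed.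

Step 2
Reactants: 3 rings F-E aldehyde
Product: 5 3,5-dimethoxy-4-(3,4,5-trimethoxyphenoxy)phenol (rings F-E phenol), via aryl formate 4 (not isolated)
Conditions: mCPBA (1.3 equiv), CH2Cl2, 0 °C to 40 °C; aq NaHCO3 wash; then K2CO3 (10 mol %), MeOH, rt
Reagents that add atoms: mCPBA, OOC(=O)c1cccc(Cl)c1
Why: In this Baeyer–Villiger oxidation of an electron-rich benzaldehyde (Dakin-type result) the trioxygenated aryl group migrates rather than hydride, and formate 4 is methanolysed only after the peracid is washed out, so the oxidisable p-aryloxyphenol never meets oxidant.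

Step 3
Reactants: 5 rings F-E phenol; 6 3,4-dichlorocyclobut-3-ene-1,2-dione (squaric acid dichloride)
Product: 8 3-[3,5-dimethoxy-4-(3,4,5-trimethoxyphenoxy)phenoxy]-4-methoxycyclobut-3-ene-1,2-dione (aryl methyl squarate), via chloro methoxy squarate 7 (not isolated)
Conditions: 6, MeOH (1.0 equiv), CH2Cl2, 0 °C to rt, HCl swept out with Ar; then 5 (0.95 equiv), iPr2NEt (1.1 equiv), −40 to 0 °C; short silica plug
Reagents that add atoms: methanol, CO
Why: These are two successive addition–elimination reactions on a vinylogous acid chloride, in which the first chloride of 6 reacts much faster than the second because the methoxy group of 7 is a strong donor, and adding the phenol last with a non-nucleophilic base leaves no methanol or methoxide to transesterify the activated aryl ester 8.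

Step 4 (key step)
Reactants: 8 aryl methyl squarate; 9 methyl vinyl ether
Product: 14 2-[3,5-dimethoxy-4-(3,4,5-trimethoxyphenoxy)phenoxy]-3,4,5-trimethoxyphenol (rings F-E-D phenol), via 1-methoxyvinyllithium 10 (not isolated), via lithium alkoxide 11 (not isolated), via cyclobutenone methyl ether 12 (not isolated), via dienylketene 13 (not isolated)
Conditions: 9 (1.5 equiv), t-BuLi (1.1 equiv), THF, −78 to 0 °C; cannulate into 8, THF, −78 °C, 30 min; MeOTf (1.1 equiv, matched to the organolithium charge), −78 to 0 °C; add toluene, distil out THF, 110 °C, 2 h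
Reagents that add atoms: methyl trifluoromethanesulfonate, COS(=O)(=O)C(F)(F)F
Why: In this Moore-type squarate-to-arene ring expansion started by an acetyl anion equivalent, 10 adds 1,2 to the carbonyl next to C–OMe (the more electrophilic and less hindered one, being only the vinylogous ester of the weaker donor OAr) and so joins two natural acceptor carbons as D4–D5, methyl triflate caps alkoxide 11, heating opens 12 conrotatorily (methoxy outward, alkenyl inward) to the Z-dienylketene 13, and 6π closure makes D1–D6 before tautomerisation gives phenol 14, which erases the racemic quaternary centre of 11 and 12.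

Step 5
Reactants: 14 rings F-E-D phenol; 2 4-bromo-3,5-dimethoxybenzaldehyde
Product: 15 4-{2-[3,5-dimethoxy-4-(3,4,5-trimethoxyphenoxy)phenoxy]-3,4,5-trimethoxyphenoxy}-3,5-dimethoxybenzaldehyde (rings F-E-D-C aldehyde)
Conditions: CuI (20 mol %), picolinic acid (40 mol %), K3PO4 (2 equiv), DMSO, 100 °C, Ar
Reagents that add atoms: none
Why: This Ullmann-type coupling should work because D1–OH is the only free hydroxyl of 14 and still has one ortho hydrogen, the bromide is activated by the para formyl group, and the ligand system tolerates the tri-ortho-substituted ether formed, while methyl and diaryl ethers are inert.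

Step 6
Reactants: 15 rings F-E-D-C aldehyde
Product: 17 rings F-E-D-C phenol (CHO of 15 replaced by OH), via tetramer formate 16 (not isolated)
Conditions: mCPBA (1.3 equiv), CH2Cl2, 0 °C to rt; aq NaHCO3 wash; then K2CO3 (10 mol %), MeOH, rt
Reagents that add atoms: mCPBA, OOC(=O)c1cccc(Cl)c1
Why: In this Baeyer–Villiger oxidation the peracid adds to the only carbonyl group and the electron-rich ring C migrates, while near-stoichiometric peracid at low temperature leaves the polyalkoxy rings untouched.

Step 7
Reactants: 17 rings F-E-D-C phenol; 2 4-bromo-3,5-dimethoxybenzaldehyde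
Product: 18 rings F-E-D-C-B aldehyde (ring C phenol oxygen of 17 carrying a 4-formyl-2,6-dimethoxyphenyl group)
Conditions: CuI (10 mol %), picolinic acid (20 mol %), K3PO4 (2 equiv), DMSO, 90 °C, Ar
Reagents that add atoms: none
Why: This Ullmann-type coupling pairs the same partners as step 1 (a phenol with two free ortho positions and a para-formyl-activated bromide), so only the size of the nucleophile changes.

Step 8
Reactants: 18 rings F-E-D-C-B aldehyde
Product: 20 rings F-E-D-C-B phenol (CHO of 18 replaced by OH), via pentamer formate 19 (not isolated)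
Conditions: mCPBA (1.3 equiv), CH2Cl2, 0 °C to rt; aq NaHCO3 wash; then K2CO3 (10 mol %), MeOH, rt
Reagents that add atoms: mCPBA, OOC(=O)c1cccc(Cl)c1
Why: This is the same Baeyer–Villiger oxidation and formate methanolysis as in steps 2 and 6, acting on the single formyl group.

Step 9
Reactants: 20 rings F-E-D-C-B phenol; 21 2-iodo-1,3,5-trimethoxybenzene
Product: 22 pentadeca-O-methyl ether of the target (all six rings)
Conditions: CuI (20 mol %), picolinic acid (40 mol %), K3PO4 (2 equiv), DMSO, 105 °C, Ar
Reagents that add atoms: none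
Why: In this Ullmann diaryl ether synthesis with an unactivated halide the iodide is used to compensate, its small ortho methoxy groups can chelate copper, phenoxide 20 is unhindered, and bringing in ring A already fully oxygenated saves one oxidation step.

Step 10
Reactants: 22 pentadeca-O-methyl ether
Product: 23 target CNP0175585.0
Conditions: BBr3 (45 equiv), CH2Cl2, −78 °C to rt, 36 h, Ar; then H2O, 0 °C; EtOAc extraction; LH-20 dextran gel, degassed MeOH
Reagents that add atoms: none
Why: In this Lewis acid ether cleavage BBr3 binds each methoxy oxygen and bromide attacks the methyl carbon by SN2, which cannot occur at the sp2 carbons of the five diaryl ether bonds, so only the fifteen O–CH3 bonds break and hydrolysis of the aryl borates frees fifteen phenols; no stereocentre is involved.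

## Compound list
1 | 3,4,5-trimethoxyphenol | COc1cc(O)cc(OC)c1OC | starting material
2 | 4-bromo-3,5-dimethoxybenzaldehyde | COc1cc(C=O)cc(OC)c1Br | starting material
3 | 3,5-dimethoxy-4-(3,4,5-trimethoxyphenoxy)benzaldehyde | COc1cc(Oc2c(OC)cc(C=O)cc2OC)cc(OC)c1OC | intermediate
4 | 3,5-dimethoxy-4-(3,4,5-trimethoxyphenoxy)phenyl formate (not isolated) | COc1cc(Oc2c(OC)cc(OC=O)cc2OC)cc(OC)c1OC | intermediate
5 | 3,5-dimethoxy-4-(3,4,5-trimethoxyphenoxy)phenol | COc1cc(Oc2c(OC)cc(O)cc2OC)cc(OC)c1OC | intermediate
6 | 3,4-dichlorocyclobut-3-ene-1,2-dione (squaric acid dichloride) | O=C1C(=O)C(Cl)=C1Cl | starting material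
7 | 3-chloro-4-methoxycyclobut-3-ene-1,2-dione (not isolated) | COC1=C(Cl)C(=O)C1=O | intermediate
8 | 3-[3,5-dimethoxy-4-(3,4,5-trimethoxyphenoxy)phenoxy]-4-methoxycyclobut-3-ene-1,2-dione | COC1=C(Oc2cc(OC)c(Oc3cc(OC)c(OC)c(OC)c3)c(OC)c2)C(=O)C1=O | intermediate
9 | methyl vinyl ether (methoxyethene) | COC=C | starting material
10 | 1-methoxyvinyllithium (not isolated) | [Li]C(=C)OC | intermediate
11 | lithium 3-(rings F-E aryloxy)-2-methoxy-1-(1-methoxyvinyl)-4-oxocyclobut-2-en-1-olate, racemic (not isolated) | [Li]OC1(C(=C)OC)C(OC)=C(Oc2cc(OC)c(Oc3cc(OC)c(OC)c(OC)c3)c(OC)c2)C1=O | intermediate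
12 | 2-(rings F-E aryloxy)-3,4-dimethoxy-4-(1-methoxyvinyl)cyclobut-2-en-1-one, racemic (not isolated) | COC1(C(=C)OC)C(OC)=C(Oc2cc(OC)c(Oc3cc(OC)c(OC)c(OC)c3)c(OC)c2)C1=O | intermediate
13 | (3Z)-2-(rings F-E aryloxy)-3,4,5-trimethoxyhexa-1,3,5-trien-1-one, dienylketene (not isolated) | O=C=C(Oc1cc(OC)c(Oc2cc(OC)c(OC)c(OC)c2)c(OC)c1)/C(OC)=C(OC)\C(=C)OC | intermediate
14 | 2-[3,5-dimethoxy-4-(3,4,5-trimethoxyphenoxy)phenoxy]-3,4,5-trimethoxyphenol | COc1cc(O)c(Oc2cc(OC)c(Oc3cc(OC)c(OC)c(OC)c3)c(OC)c2)c(OC)c1OC | intermediate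
15 | rings F-E-D-C aldehyde: 4-{2-[3,5-dimethoxy-4-(3,4,5-trimethoxyphenoxy)phenoxy]-3,4,5-trimethoxyphenoxy}-3,5-dimethoxybenzaldehyde | COc1cc(Oc4c(OC)cc(C=O)cc4OC)c(Oc2cc(OC)c(Oc3cc(OC)c(OC)c(OC)c3)c(OC)c2)c(OC)c1OC | intermediate
16 | rings F-E-D-C formate: CHO of 15 replaced by OCHO (not isolated) | COc1cc(Oc4c(OC)cc(OC=O)cc4OC)c(Oc2cc(OC)c(Oc3cc(OC)c(OC)c(OC)c3)c(OC)c2)c(OC)c1OC | intermediate
17 | rings F-E-D-C phenol: CHO of 15 replaced by OH | COc1cc(Oc4c(OC)cc(O)cc4OC)c(Oc2cc(OC)c(Oc3cc(OC)c(OC)c(OC)c3)c(OC)c2)c(OC)c1OC | intermediate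
18 | rings F-E-D-C-B aldehyde: phenol O of 17 bearing 4-formyl-2,6-dimethoxyphenyl | COc1cc(Oc4c(OC)cc(Oc5c(OC)cc(C=O)cc5OC)cc4OC)c(Oc2cc(OC)c(Oc3cc(OC)c(OC)c(OC)c3)c(OC)c2)c(OC)c1OC | intermediate
19 | rings F-E-D-C-B formate: CHO of 18 replaced by OCHO (not isolated) | COc1cc(Oc4c(OC)cc(Oc5c(OC)cc(OC=O)cc5OC)cc4OC)c(Oc2cc(OC)c(Oc3cc(OC)c(OC)c(OC)c3)c(OC)c2)c(OC)c1OC | intermediate
20 | rings F-E-D-C-B phenol: CHO of 18 replaced by OH | COc1cc(Oc4c(OC)cc(Oc5c(OC)cc(O)cc5OC)cc4OC)c(Oc2cc(OC)c(Oc3cc(OC)c(OC)c(OC)c3)c(OC)c2)c(OC)c1OC | intermediate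
21 | 2-iodo-1,3,5-trimethoxybenzene | COc1cc(OC)c(I)c(OC)c1 | starting material
22 | pentadeca-O-methyl ether of the target: phenol O of 20 bearing 2,4,6-trimethoxyphenyl | COc1cc(Oc4c(OC)cc(Oc5c(OC)cc(Oc6c(OC)cc(OC)cc6OC)cc5OC)cc4OC)c(Oc2cc(OC)c(Oc3cc(OC)c(OC)c(OC)c3)c(OC)c2)c(OC)c1OC | intermediate
23 | CNP0175585.0 (achiral hexameric phlorotannin, C36H26O20) | Oc1cc(O)c(Oc2cc(O)c(Oc3cc(O)c(Oc4cc(O)c(O)c(O)c4Oc4cc(O)c(Oc5cc(O)c(O)c(O)c5)c(O)c4)c(O)c3)c(O)c2)c(O)c1 | target

## Step count and risks
Total steps: 10. Longest linear sequence: 10 (1 or 2 to 23; the route is fully linear).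

**Step 4 is the most likely to fail.**
- 10 may displace aryloxide from 8 by addition–elimination instead of adding 1,2.
- The preference for the carbonyl next to C–OMe may be only moderate.
- Capping of the tertiary alkoxide may be incomplete.

The fallback sets out from 5 and comes back at 14. Ring D is then bought rather than built. Phenol 5 is coupled (CuI, picolinic acid, K3PO4, DMSO, 100 °C) with commercial 2-bromo-3,4,5-trimethoxybenzaldehyde (COc1cc(C=O)c(Br)c(OC)c1OC), whose bromide is activated by the ortho formyl group. This gives 2-[3,5-dimethoxy-4-(3,4,5-trimethoxyphenoxy)phenoxy]-3,4,5-trimethoxybenzaldehyde F1. mCPBA turns it into the corresponding aryl formate F2, and catalytic K2CO3 in MeOH releases 14. This replaces steps 3 and 4 by two steps.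

**Step 9 is the second risk.** The iodide is electron-rich, di-ortho-substituted and unactivated, so protodeiodination or low conversion is likely. The fallback sets out from 20 and comes back at 23.
- Phenol 20 is coupled with the activated bromide 2, exactly as in step 7, to give the rings F-E-D-C-B-A aldehyde F3.
- mCPBA gives the hexamer formate F4, and methanolysis gives the hexamer phenol F5. F5 is the tetradecamethyl ether with the para hydroxyl of ring A already free.
- The BBr3 conditions of step 10 convert F5 into 23. This costs one extra step.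

**Step 10 is the third risk.** Fifteen cleavages must all go to completion, insoluble borate intermediates can stall the reaction, and the pyrogallol-type product oxidises in air during purification. The fallback sets out from 22 and comes back at 23.
- The crude polyphenol from the BBr3 reaction is not purified. It is captured with Ac2O in pyridine as the pentadecaacetate F6.
- F6 is air-stable and can be chromatographed on silica, which removes partly methylated material.
- Acid-catalysed methanolysis (1 % HCl in degassed MeOH, 40 °C, Ar) then releases pure 23, and only volatile material needs to be evaporated.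

## Further compounds
F1 | step 4 | 2-[3,5-dimethoxy-4-(3,4,5-trimethoxyphenoxy)phenoxy]-3,4,5-trimethoxybenzaldehyde | COc1cc(C=O)c(Oc2cc(OC)c(Oc3cc(OC)c(OC)c(OC)c3)c(OC)c2)c(OC)c1OC
F2 | step 4 | 2-[3,5-dimethoxy-4-(3,4,5-trimethoxyphenoxy)phenoxy]-3,4,5-trimethoxyphenyl formate | COc1cc(OC=O)c(Oc2cc(OC)c(Oc3cc(OC)c(OC)c(OC)c3)c(OC)c2)c(OC)c1OC
F3 | step 9 | rings F-E-D-C-B-A aldehyde: phenol O of 20 bearing 4-formyl-2,6-dimethoxyphenyl | COc1cc(Oc4c(OC)cc(Oc5c(OC)cc(Oc6c(OC)cc(C=O)cc6OC)cc5OC)cc4OC)c(Oc2cc(OC)c(Oc3cc(OC)c(OC)c(OC)c3)c(OC)c2)c(OC)c1OC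
F4 | step 9 | hexamer formate: CHO of F3 replaced by OCHO | COc1cc(Oc4c(OC)cc(Oc5c(OC)cc(Oc6c(OC)cc(OC=O)cc6OC)cc5OC)cc4OC)c(Oc2cc(OC)c(Oc3cc(OC)c(OC)c(OC)c3)c(OC)c2)c(OC)c1OC
F5 | step 9 | hexamer phenol: tetradeca-O-methyl ether of the target with free para OH on ring A | COc1cc(Oc4c(OC)cc(Oc5c(OC)cc(Oc6c(OC)cc(O)cc6OC)cc5OC)cc4OC)c(Oc2cc(OC)c(Oc3cc(OC)c(OC)c(OC)c3)c(OC)c2)c(OC)c1OC
F6 | step 10 | pentadecaacetate of the target | CC(=O)Oc1cc(OC(C)=O)c(Oc2cc(OC(C)=O)c(Oc3cc(OC(C)=O)c(Oc4cc(OC(C)=O)c(OC(C)=O)c(OC(C)=O)c4Oc4cc(OC(C)=O)c(Oc5cc(OC(C)=O)c(OC(C)=O)c(OC(C)=O)c5)c(OC(C)=O)c4)c(OC(C)=O)c3)c(OC(C)=O)c2)c(OC(C)=O)c1
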